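**Strategy.** The target is a brominated triphlorethol: ring A (2,4,6-trihydroxyphenyl), central ring B (ether oxygens at B1 and B4, hydroxyls at B3 and B5) and ring C (4-bromo-3,5-dihydroxyphenyl). The plan rests on disconnecting the B3–O and B5–O bonds that flank the ether carbon B4. Both oxygens are carried as formyl groups: in dialdehyde 9 they have already made a B4–F bond reactive enough for SNAr by the ring C phenoxide, and a single twofold Dakin-type Baeyer–Villiger oxidation then converts them into the two hydroxyls of diol 11. Methylation, selective Ullmann coupling at the B1 bromide with the ring A phenol and global demethylation finish the synthesis.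

Key step: step 5

Remark: the molecule has no stereocentres. 2,4,6-Trimethoxyphenol (13), 4-bromo-2,6-dimethoxyphenol and 2-iodo-1,3,5-trimethoxybenzene are assumed to be purchasable. Methyl is the only phenol protecting group because BBr3 removes it without touching C–Br bonds.

Step 1
Reactants: 1 5-bromo-2-fluorobenzaldehyde
Product: 2 4-bromo-2-(dimethoxymethyl)-1-fluorobenzene
Conditions: HC(OMe)3, TsOH·H2O (cat.), MeOH, 50 °C; then Et3N
Reagents that add atoms: trimethyl orthoformate, COC(OC)OC; methanol, CO
Why: Acid-catalysed acetalisation, driven to completion by the orthoester as water scavenger, should mask the aldehyde against the lithium amide of the next step while leaving C–F and C–Br untouched.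

Step 2
Reactants: 2 4-bromo-2-(dimethoxymethyl)-1-fluorobenzene
Product: 5 5-bromo-2-fluorobenzene-1,3-dicarbaldehyde, via aryllithium 3 (not isolated), via formyl acetal 4 (not isolated)
Conditions: LiN(iPr)2 (LDA), THF, −78 °C; DMF, −78 → −40 °C; poured into cold 2 M HCl, then rt
Reagents that add atoms: N,N-dimethylformamide, CN(C)C=O; water, O
Why: Directed ortho-lithiation should remove the ring proton next to fluorine, the most acidic one, at −78 °C without bromine–lithium exchange or aryne formation; formylation of the aryllithium with DMF and an acidic quench (which protonates the liberated amines and hydrolyses the dimethyl acetal) should then deliver the dialdehyde.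

Step 3
Reactants: 6 2-bromo-1,3-dimethoxybenzene
Product: 8 4-bromo-3,5-dimethoxyphenol, via pinacol boronate 7 (not isolated)
Conditions: [Ir(OMe)(cod)]2 (cat.), dtbpy (cat.), B2pin2 (0.6 equiv), THF, 80 °C; then 30% H2O2, NaOH (1 equiv), THF/H2O, 0 °C → rt
Reagents that add atoms: hydrogen peroxide, OO
Why: Sterically controlled iridium-catalysed C–H borylation should occur only at C5–H, the one ring hydrogen without an ortho substituent, and tolerate the C–Br bond; alkaline peroxide oxidation of the C–B bond (aryl shift from boron to oxygen) then gives the phenol in the same flask.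

Step 4
Reactants: 5 5-bromo-2-fluorobenzene-1,3-dicarbaldehyde; 8 4-bromo-3,5-dimethoxyphenol
Product: 9 5-bromo-2-(4-bromo-3,5-dimethoxyphenoxy)benzene-1,3-dicarbaldehyde
Conditions: K2CO3, DMF, rt
Reagents that add atoms: none
Why: Nucleophilic aromatic substitution (SNAr) should be easy because the Meisenheimer adduct at the C–F carbon is stabilised by two ortho formyl groups and fluoride is the best leaving group, whereas neither aryl bromide sits ortho or para to an acceptor.

Step 5
Reactants: 9 5-bromo-2-(4-bromo-3,5-dimethoxyphenoxy)benzene-1,3-dicarbaldehyde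
Product: 11 5-bromo-2-(4-bromo-3,5-dimethoxyphenoxy)benzene-1,3-diol, via bis-formate 10 (not isolated)
Conditions: mCPBA (3 equiv), CH2Cl2, 0 → 40 °C; aq. Na2S2O3/NaHCO3 wash; then K2CO3 (cat.), MeOH, 0 °C → rt, N2
Reagents that add atoms: 3-chloroperoxybenzoic acid, OOC(=O)c1cccc(Cl)c1
Why: The peracid adds to each formyl carbon to give a Criegee adduct, the attached ring B carbon (future B3, then B5) migrates from carbon to the peroxide oxygen with loss of 3-chlorobenzoate, and the resulting bis-formate 10 is cleaved by methanolysis to release B3–OH and B5–OH. This is the Dakin-type Baeyer–Villiger oxidation known for ortho-alkoxy- and ortho-aryloxybenzaldehydes. No ring is closed and no stereocentre is formed. The selectivity needed is aryl over hydride migration at both formyl groups; the lone pair of the B4 ether oxygen, ortho to each migrating carbon, should stabilise the electron-poor migration transition state, and the unbuffered medium keeps the formates intact so that no free resorcinol meets the peracid. The aryl bromides and methyl ethers are inert to mCPBA, and the bromine on ring C tempers that ring against electrophilic attack.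

Step 6
Reactants: 11 5-bromo-2-(4-bromo-3,5-dimethoxyphenoxy)benzene-1,3-diol
Product: 12 5-bromo-2-(4-bromo-3,5-dimethoxyphenoxy)-1,3-dimethoxybenzene
Conditions: MeI, K2CO3, DMF, rt
Reagents that add atoms: iodomethane, CI
Why: Williamson O-methylation of both phenols should be straightforward and leaves phenol 13 as the only oxygen nucleophile in the following coupling.

Step 7
Reactants: 12 5-bromo-2-(4-bromo-3,5-dimethoxyphenoxy)-1,3-dimethoxybenzene; 13 2,4,6-trimethoxyphenol
Product: 14 2-[4-(4-bromo-3,5-dimethoxyphenoxy)-3,5-dimethoxyphenoxy]-1,3,5-trimethoxybenzene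
Conditions: CuI (cat.), picolinic acid (cat.), K3PO4, 13 (1.2 equiv), DMSO, 90 °C, Ar
Reagents that add atoms: none
Why: Ullmann-type copper-catalysed C–O coupling with a picolinate ligand accepts di-ortho-substituted phenols; the ring B bromide, which has two ortho hydrogens, should be activated far faster than the ring C bromide buried between two methoxy groups, and the bulky phenoxide reinforces that steric preference.

Step 8
Reactants: 14 2-[4-(4-bromo-3,5-dimethoxyphenoxy)-3,5-dimethoxyphenoxy]-1,3,5-trimethoxybenzene
Product: 15 2-[4-(4-bromo-3,5-dihydroxyphenoxy)-3,5-dihydroxyphenoxy]benzene-1,3,5-triol (target)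
Conditions: BBr3 (excess), CH2Cl2, −78 °C → rt; then H2O, 0 °C, Ar
Reagents that add atoms: none
Why: Lewis-acid ether cleavage should remove all seven methyl groups, since BBr3 coordinates each methoxy oxygen and bromide attacks the methyl carbon, while the diaryl ether bonds (no sp3 carbon to attack) and the aryl bromide are inert and hydrolysis frees the phenols.

**Compound list**
1 | 5-bromo-2-fluorobenzaldehyde | O=Cc1cc(Br)ccc1F | starting material
2 | 4-bromo-2-(dimethoxymethyl)-1-fluorobenzene | COC(OC)c1cc(Br)ccc1F | intermediate
3 | [5-bromo-3-(dimethoxymethyl)-2-fluorophenyl]lithium | COC(OC)c1cc(Br)cc([Li])c1F | intermediate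
4 | 5-bromo-3-(dimethoxymethyl)-2-fluorobenzaldehyde | COC(OC)c1cc(Br)cc(C=O)c1F | intermediate
5 | 5-bromo-2-fluorobenzene-1,3-dicarbaldehyde | O=Cc1cc(Br)cc(C=O)c1F | intermediate
6 | 2-bromo-1,3-dimethoxybenzene | COc1cccc(OC)c1Br | starting material
7 | 2-(4-bromo-3,5-dimethoxyphenyl)-4,4,5,5-tetramethyl-1,3,2-dioxaborolane | COc1cc(B2OC(C)(C)C(C)(C)O2)cc(OC)c1Br | intermediate
8 | 4-bromo-3,5-dimethoxyphenol | COc1cc(O)cc(OC)c1Br | intermediate
9 | 5-bromo-2-(4-bromo-3,5-dimethoxyphenoxy)benzene-1,3-dicarbaldehyde | O=Cc1cc(Br)cc(C=O)c1Oc1cc(OC)c(Br)c(OC)c1 | intermediate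
10 | 5-bromo-2-(4-bromo-3,5-dimethoxyphenoxy)-1,3-phenylene diformate | O=COc1cc(Br)cc(OC=O)c1Oc1cc(OC)c(Br)c(OC)c1 | intermediate
11 | 5-bromo-2-(4-bromo-3,5-dimethoxyphenoxy)benzene-1,3-diol | Oc1cc(Br)cc(O)c1Oc1cc(OC)c(Br)c(OC)c1 | intermediate
12 | 5-bromo-2-(4-bromo-3,5-dimethoxyphenoxy)-1,3-dimethoxybenzene | COc1cc(Br)cc(OC)c1Oc1cc(OC)c(Br)c(OC)c1 | intermediate
13 | 2,4,6-trimethoxyphenol | COc1cc(OC)c(O)c(OC)c1 | starting material
14 | 2-[4-(4-bromo-3,5-dimethoxyphenoxy)-3,5-dimethoxyphenoxy]-1,3,5-trimethoxybenzene | COc1cc(OC)c(Oc2cc(OC)c(Oc3cc(OC)c(Br)c(OC)c3)c(OC)c2)c(OC)c1 | intermediate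
15 | 2-[4-(4-bromo-3,5-dihydroxyphenoxy)-3,5-dihydroxyphenoxy]benzene-1,3,5-triol | Oc1cc(O)c(Oc2cc(O)c(Oc3cc(O)c(Br)c(O)c3)c(O)c2)c(O)c1 | target

**Step count.** Total: 8 steps. Longest linear sequence: 7 steps (1 → 2 → 5 → 9 → 11 → 12 → 14 → 15, that is steps 1, 2, 4, 5, 6, 7 and 8); step 3 is the one-step side branch to ring C.

**Steps most likely to fail**

Step 5. Hydride migration may compete with aryl migration in one or both Criegee adducts, because ring B carries a second carbonyl group and a bromine and its ether oxygen is twisted out of conjugation. This would lead to carboxylic acids, or the oxidation may stall after the first formyl group. The fallback gives up the formyl-to-hydroxyl conversion and forms the hindered B4–O–C ether by oxidative copper coupling, with the B3 and B5 oxygens already present as methoxy groups. It sets out from boronate 7, isolated by stopping step 3 before the peroxide stage. Cleavage of the pinacol ester with NaIO4 and NH4OAc in acetone/water should give (4-bromo-3,5-dimethoxyphenyl)boronic acid F1. Chan–Lam coupling of F1 with purchased 4-bromo-2,6-dimethoxyphenol (Cu(OAc)2, pyridine, Et3N, 4 Å molecular sieves, CH2Cl2, air, rt) tolerates aryl bromides and di-ortho-substituted phenols and should give 12 directly. The fallback rejoins the route at 12, before step 7.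

Step 7. C–O bond formation with the di-ortho-substituted, easily oxidised phenoxide of 13 may be slow, so that protodebromination, phenol oxidation or reaction at the ring C bromide takes over. The fallback reverses the roles of the partners. It sets out from 12: hydroxylation of the unhindered ring B bromide (Pd2(dba)3, tBuXPhos, KOH, dioxane/H2O, 100 °C), which the bulky ligand should direct away from the flanked ring C bromide, gives 4-(4-bromo-3,5-dimethoxyphenoxy)-3,5-dimethoxyphenol F2. Ullmann coupling of this unhindered phenoxide with purchased 2-iodo-1,3,5-trimethoxybenzene (CuI, picolinic acid, K3PO4, DMSO, 90 °C), in which the iodide should react ahead of the ring C bromide, returns to the route at 14.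

Step 8. Cleavage of the seven methyl ethers may be incomplete, and the very polar, oxidation-prone polyphenol may be lost during chromatographic isolation. The fallback isolates the product through a derivative. It sets out from 14: after the BBr3 treatment and quench, the crude residue is acetylated (Ac2O, pyridine, DMAP cat., rt) to 2-[4-(3,5-diacetoxy-4-bromophenoxy)-3,5-diacetoxyphenoxy]benzene-1,3,5-triyl triacetate F3. F3 can be purified on silica, and partially methylated fractions can be separated and resubmitted to BBr3. Acid-catalysed transesterification (HCl in MeOH, made from AcCl, rt, Ar) with isolation by evaporation alone returns to the route at 15.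

**Further compounds**
F1 | step 5 | (4-bromo-3,5-dimethoxyphenyl)boronic acid | COc1cc(B(O)O)cc(OC)c1Br
F2 | step 7 | 4-(4-bromo-3,5-dimethoxyphenoxy)-3,5-dimethoxyphenol | COc1cc(O)cc(OC)c1Oc1cc(OC)c(Br)c(OC)c1
F3 | step 8 | 2-[4-(3,5-diacetoxy-4-bromophenoxy)-3,5-diacetoxyphenoxy]benzene-1,3,5-triyl triacetate | CC(=O)Oc1cc(OC(C)=O)c(Oc2cc(OC(C)=O)c(Oc3cc(OC(C)=O)c(Br)c(OC(C)=O)c3)c(OC(C)=O)c2)c(OC(C)=O)c1
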